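Do not read the steady fall of the solid substrate as the progress of the reaction: at 1.33 min it stands at 80.0 % in Sunday's run with 7 mM of catalyst and at 80.0 % in Friday's with 28 mM, a start slope of 0.150 min⁻¹ of the charge in both.

in all of them: solid substrate 0.50 M

| flask | partner | second substrate | catalyst | remark | time |
|---|---|---|---|---|---|
| Sunday's | 0.60 M | 0.50 M | 7 mM | run made earlier |  |
| Friday's | 0.60 M | 0.50 M | 28 mM | run made earlier |  |
| flask | 0.600 M | 0.500 M | 14 mM |  | 10 min |

| run | time / min | target / % | solid substrate / % |
|---|---|---|---|
| Sunday's | 1.33 | 6.1 | 80.0 |
| Sunday's | 3.00 | 19.9 | 58.8 |
| Sunday's | 4.00 | 28.2 | 47.7 |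
| Sunday's | 6.00 | 45.4 | 25.2 |
| Sunday's | 8.00 | 59.1 | 3.5 |
| Sunday's | 10.0 | 69.5 | 0.7 |
| Friday's | 0.833 | 6.1 | 86.7 |
| Friday's | 1.33 | 14.7 | 80.0 |
| Friday's | 2.00 | 20.4 | 70.2 |
| Friday's | 3.00 | 32.3 | 54.5 |
| Friday's | 4.00 | 44.0 | 41.6 |
| Friday's | 6.00 | 65.1 | 15.4 |
| Friday's | 10.0 | 81.5 | 1.0 |

(readings scatter by 1 percentage point)

- delta: doubling the amount of partner, all else as stated
- epsilon: doubling the dissolution coefficient of the solid substrate, all else as stated
- zeta: doubling the amount of catalyst, all else as stated
- theta: doubling the solubility of the solid substrate, all else as stated

1. the target standing at 10 min, as a percentage of the solid substrate charged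
2. the change that raises the amount of target at 10 min, in percent of the solid substrate charged most ("none" if none brings more than 2 percentage points) (delta / epsilon / zeta / theta / none)
3. amount of target at 10 min, in percent of the solid substrate charged, after delta

- solid substrate is a solid; its amount is given per volume of the solution
- the earlier runs were read with a standard deviation of 1 percentage point
- at the start none of the solid substrate is in solution

Draw this flask's curve from those runs. Give its solid the same start slope and put the knee near 8.00 min, where Sunday's solid reads 3.5 %. Let the target cross the solid between 3.00 min and 6.00 min, because Friday's readings cross between 3.00 min and 4.00 min, Sunday's between 4.00 min and 6.00 min, and this flask's catalyst charge lies between theirs. Then ask what level the target runs into, and reckon the partner cover, the test for the limiting reagent, which is tighter than it looks if the second substrate takes partner too: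

cover = [partner] charged / [solid substrate] charged = 120 %

Now read the bend in Friday's run. The target readings climb 0.0410 min⁻¹ from 6.00 min to 10.0 min against 0.117 min⁻¹ from 3.00 min to 4.00 min, although the dissolved stock, solid lost minus target, reads 17.5 % at the end against 14.4 % at 4.00 min, so take the partner to be thinning.

Doubling this flask's catalyst gives Friday's recipe, so read that change off Friday's last target reading, 81.5 %. Commit to a target above the midpoint of the two runs, 75.5 %, and below Friday's. Choose delta, which lifts the cover to 240 %, and expect the target to come close to the charge.

The forecast gave 76 %, delta and 89 % after delta, on the ground that “Late in the run the limit is chemical, with depleted partner and second substrate”.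

The flask gives 79.9 %, inside my bracket, and delta is best, worth 19 percentage points and reaching 98.9 %, against 1.6 points for zeta. At 10.0 min, 13.3 % of the partner still stands. Per solid charged, target, second product and that partner sum to 120 %, which is the cover.

    starting material + partner + catalyst → catalyst + target (k = 2.00 M⁻² s⁻¹)
    second substrate + partner + catalyst → catalyst + second product (k = 0.110 M⁻² s⁻¹)
    solid substrate ⇌ starting material, rate k3*(cs3 - [starting material]) while solid is left; crystals form when [starting material] > cs3 (solubility = 0.490 M, k = 0.00270 s⁻¹)

Charge 0.24 M of partner instead: the cover drops to 48.0 %, and if that cover is spent whole in the split this flask shows at 10.0 min, 76.8 % to target, the estimate is 36.9 %. The computed neighbour holds 37.9 % of target, with 62.1 % as starting material and 3.2 % of its partner unspent.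

(The data were computed with constants of no real substance; scatter was added.)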